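In a one-step world whose rate follows the catalyst, 3.95 times the catalyst gives that same factor in early product. Your two earlier runs turn a starting material into product, with a solid reagent present, at different amounts of catalyst.

| flask | starting material | solid reagent | catalyst | remark | time |
|---|---|---|---|---|---|
| midnight | 1.5 M | 1.8 M | 4.3 mM | run made earlier |  |
| winter | 1.5 M | 1.8 M | 17 mM | run made earlier |  |
| flask | 1.5 M | 1.80 M | 8.7 mM |  | 8.0 h |

- midnight (time / h: product / %): 1.00: 0.4; 2.00: 0.6; 3.00: 2.2; 4.00: 2.8; 5.00: 4.0; 6.00: 5.8
- winter (time / h: product / %): 0.333: 0.2; 1.00: 2.6; 2.00: 9.0; 3.00: 16.5; 4.00: 24.1; 5.00: 32.5; 6.00: 39.4

(each reading ± 0.3 percentage points)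

- given per volume of solution although it is solid: solid reagent
- at the start none of the solid reagent is in solution

- alpha: doubling the amount of catalyst, all else as stated
- eta: doubling the solubility of the solid reagent, all else as stated
- beta: doubling the dissolution coefficient of the solid reagent, all else as stated

- amount of product at 8.0 h, in percent of the starting material charged
- the change that raises the amount of product at 8.0 h, in percent of the starting material charged most ("none" if none brings more than 2 percentage points) (alpha / eta / beta / none)
- amount of product at 8.0 h, in percent of the starting material charged, after alpha

Yet at 6.00 h the winter run holds 39.4 % against 5.8 % in the midnight run, which is 6.79 times the product from 3.95 times the catalyst.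

But product starts slowly: in the winter run it grows 3.46 times between 1.00 h and 2.00 h. So suppose catalyst simply speeds the flask's clock (variable time normalisation). Then hours times catalyst, divided by the winter catalyst, gives a flask's winter time, its place on the winter curve. The last midnight reading has a winter time of 1.52 h, where a straight line between winter readings gives 5.91 %, close to the 5.8 % read. So the odd factor can be read as the curve's bend.

Your flask's winter time is 4.09 h, so the line through the later winter readings gives 24.8 %. Doubling the catalyst doubles that time to 8.18 h, past the last winter reading, and the line carried on gives 56.1 %.

The forecast gives 22 % for the flask, below your figure, and 56 % after alpha, reasoning: “Four times the catalyst gives about seven times the rate, so the dependence is steeper than first order”.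

The flask gives 25.3 %, and 53.9 % after alpha, which gains 29 percentage points against 17 points for eta and 0.12 points for beta.

    starting material + catalyst → catalyst + intermediate (k = 0.00820 M⁻¹ s⁻¹)
    partner + catalyst + intermediate → catalyst + product (k = 0.00400 M⁻² s⁻¹)
    solid reagent ⇌ partner, rate k3*(cs3 - [partner]) while solid is left; crystals form when [partner] > cs3 (solubility = 0.540 M, k = 0.00270 s⁻¹)

Both reaction steps in these equations carry the catalyst, the dissolving of the solid reagent does not, and the flask's 25.3 % stands beside the 24.8 % read at 4.09 h of winter time. Now take a neighbouring flask with 0.015 M of catalyst and the same 8.0 h. Its winter time is 7.06 h, past the last winter reading, and the same line carried on gives 47.5 %. That neighbouring flask gives 47.0 %, with 50.1 % standing as intermediate and 2.89 % as starting material.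

The numbers in the tables stem from a simulated flask for an exercise; the scatter is artificial.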